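Watch the free nucleophile.

    electrophile + nucleophile ⇌ acid set free + target (K1 = 0.19, k1 = 0.23 /M/s)
    nucleophile + acid set free ⇌ protonated nucleophile, settled at all times (K2 = 23000 /M)
    target ⇌ isomer of the product (K3 = 0.55, k3 = 0.024 /s)
    nucleophile ⇌ dormant form (K4 = 0.65, k4 = 0.020 /s)

common to all: electrophile 0.020 M; time 6.0 min
- Tuesday's: nucleophile 0.0300 M (fed, over 80 s); the fed solution adds 0.10 times the starting volume
- Friday's: nucleophile 0.0450 M (fed, over 80 s); the fed solution adds 0.10 times the starting volume

1. part of the electrophile that has reacted at the end, Tuesday's
2. part of the electrophile that has reacted at the end, Friday's
3. what raising the concentration of nucleophile from its lowest to its highest value here does to the part of the electrophile that has reacted (changes below 5 percentage points count as none) (no change / it falls / it rises)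

- amounts are per litre of the starting volume; all of the dose is in the solution fed
- run time (Tuesday's): 6.0 min

You wanted a quick number, and your hunch was to follow the nucleophile. We agree, and by hand it goes this far, with x the fraction of electrophile reacted.

1. Binding constant times charge is 690, far more than one, so acid set free takes a nucleophile each time. Each electrophile reacted therefore costs two nucleophiles.

2. The ceiling is 0.750 on Tuesday's: the nucleophile charge over two electrophile charges. Nucleophile is the limiting reagent there. Friday's ceiling is 1.12, which is above 1.

3. On Tuesday's the balance of nucleophile with dormant form relaxes with a half-life of 0.228 min, much shorter than the 6.0 min run, so we take the share 0.606 of the unprotonated nucleophile as free and the rest as dormant.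

4. Now we compare rates at one moment. At x of one half on Tuesday's, counting the isomer as target, the way back runs at 6.85% of the forward rate, far less than it. It grows as free nucleophile falls, but we drop it for this run.

5. That leaves dx/dt = κ(1 − x)(X − x), where κ = 0.00507 /s at the final volume. We let the dose arrive at its midpoint, so the clock is τ = 320 s.

6. Integrating gives x = X(E − 1)/(E − X), with E = exp[(1 − X)κτ]. Tuesday's comes to 50.0% and Friday's to 66.9%, a rise of 17 percentage points.

The forecast stands higher than our figures, at 58% and 78%, with the same verdict, it rises, on the ground that “Each electrophile consumed uses two nucleophiles, one reacting and one trapping the released acid”.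

The simulation gives 49.8% for Tuesday's and 66.9% for Friday's, so it rises, by 17 points. Tuesday's ends with nucleophile at 19.8% of its charge and dormant form at 0.00381 M. Take a neighbour of Tuesday's with 0.0075 M of nucleophile: its ceiling is 0.188, and the same κ and τ give 14.5%. That neighbour ends with 14.4% of its electrophile reacted.

Its constants were drawn at random within sensible limits.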